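**Retrosynthetic overview**
- Juncin Q ⇐ late adjustments on a 3,4‑didehydrobriarane core: Z‑semi‑reduction of a C3≡C4 alkyne, hydroxyl‑directed 11,20‑epoxidation, allylic C12 hydroxylation, inversion at C14.
- Core ⇐ transannular C1–C10 bond formation (the cembrane‑to‑briarane 3,8‑cyclisation) by trivalent‑titanium opening of a 1,14‑epoxide in a 14‑membered cembranoid; cyclohexane and ten‑membered ring form in one step.
- Cembranoid ⇐ Sonogashira closure at C4–C5; butyrolactone ⇐ reduction of a C7 alkynyl ketone; C8–C9 ⇐ aldol of a malate‑derived dioxolanone enolate.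
- C9–C4 chain ⇐ vinylogous aldol (C12–C13), directed epoxidation, asymmetric alkynylation (C2–C3), Wittig (C14=C1).
- Ring order: butyrolactone → 14‑membered carbocycle → six‑ and ten‑membered rings together → spiro‑oxirane.

Assumption: atoms carry the briarane locants C1–C20 of the target throughout, and for each enantioselective catalyst or ligand the antipode that gives the drawn configuration is meant.

**Step 1**
Reactants: 1 diethyl (2S)-2-hydroxybutanedioate
Product: 2 diethyl (2S,3R)-2-hydroxy-3-methylbutanedioate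
Conditions: LiN(i-Pr)2 (2.2 equiv), THF, −78 → −20 °C; MeI, −78 → −10 °C; AcOH quench
Reagents that add atoms: iodomethane, IC
Why: Frater–Seebach alkylation: the chelated alkoxide–enolate dianion is methylated anti to the alkoxide, setting C17 (anti, about 9:1) while C8 is untouched.

**Step 2**
Reactants: 2
Product: 3 (2S,3R)-2-hydroxy-3-methylbutanedioic acid
Conditions: KOH (aq.), EtOH, 0 °C → rt; HCl to pH 1, continuous extraction
Reagents that add atoms: potassium hydroxide, [K+].[OH-]
Why: ester saponification by acyl–oxygen cleavage; the dicarboxylate is not enolised, so neither stereocentre epimerises.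

**Step 3**
Reactants: 3
Product: 4 (2R)-2-[(2S,4S)-2-tert-butyl-5-oxo-1,3-dioxolan-4-yl]propanoic acid
Conditions: t-BuCHO, TsOH·H2O (cat.), H2SO4 (cat.), pentane, reflux, water separator; recrystallisation
Reagents that add atoms: pivalaldehyde, CC(C)(C)C=O
Why: Seebach acetalisation (self‑regeneration of stereocentres): the α‑hydroxy acid closes the five‑membered dioxolanone rather than a six‑membered ring with the distal carboxyl, and the cis acetal is the thermodynamic, crystalline isomer.

**Step 4**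
Reactants: 5 2,2-dimethoxyacetaldehyde; 6 2-(triphenyl-λ5-phosphanylidene)propanal
Product: 7 (2E)-4,4-dimethoxy-2-methylbut-2-enal
Conditions: CH2Cl2, rt
Reagents that add atoms: none
Why: Wittig olefination with a stabilised ylide gives the E‑trisubstituted enal (C13–C14=C1(C15)–C2).

**Step 5**
Reactants: 7; 8 ethynyl(trimethyl)silane
Product: 10 (3R,4E)-6,6-dimethoxy-4-methyl-1-(trimethylsilyl)hex-4-en-1-yn-3-yl acetate, via zinc alkoxide 9 (not isolated)
Conditions: Me2Zn (3 equiv), (S,S)-ProPhenol (20 mol%), Ph3P=O (40 mol%), toluene, 0 °C; then Ac2O, 0 °C → rt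
Reagents that add atoms: acetic anhydride, CC(=O)OC(C)=O
Why: Trost ProPhenol zinc‑catalysed asymmetric alkynylation of an enal sets C2 by ligand control (alkynyl transfer to the Si face), and the zinc alkoxide is acetylated in the same flask.

**Step 6**
Reactants: 10
Product: 11 (3R,4E)-4-methyl-6-oxo-1-(trimethylsilyl)hex-4-en-1-yn-3-yl acetate
Conditions: PPTS (cat.), acetone/H2O 10:1, 40 °C
Reagents that add atoms: water, O
Why: mild acetal hydrolysis frees the conjugated C13 aldehyde without ionising the secondary acetate.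

**Step 7**
Reactants: 12 3-methylbut-2-enal
Product: 13 tert-butyl(dimethyl){[(1E)-3-methylbuta-1,3-dien-1-yl]oxy}silane
Conditions: TBSOTf, Et3N, Et2O, 0 °C → rt
Reagents that add atoms: tert-butyldimethylsilyl trifluoromethanesulfonate, CC(C)(C)[Si](C)(C)OS(=O)(=O)C(F)(F)F
Why: soft enolisation with γ‑deprotonation gives the E silyl dienol ether that supplies C9–C12 and C20.

**Step 8**
Reactants: 11; 13
Product: 14 (3R,4E,6S,8E)-6-hydroxy-4,8-dimethyl-10-oxo-1-(trimethylsilyl)deca-4,8-dien-1-yn-3-yl acetate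
Conditions: B-phenyl oxazaborolidinone from N-tosyl-D-tryptophan (50 mol%), i-PrOH (1.2 equiv), EtCN, −78 °C
Reagents that add atoms: none
Why: vinylogous Mukaiyama aldol reaction of an aldehyde‑derived silyl dienol ether: γ‑attack gives the E‑enal directly, and the oxazaborolidinone‑bound aldehyde is attacked on one face, setting C13.

**Step 9**
Reactants: 14
Product: 15 threo epoxy alcohol (1S)-1-{(2R,3R)-3-[(1S,3E)-1-hydroxy-3-methyl-5-oxopent-3-en-1-yl]-2-methyloxiran-2-yl}-3-(trimethylsilyl)prop-2-yn-1-yl acetate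
Conditions: mCPBA, NaHCO3, CH2Cl2, −10 → 0 °C
Reagents that add atoms: 3-chloroperbenzoic acid, OOC(=O)c1cccc(Cl)c1
Why: hydroxyl‑directed (Henbest) epoxidation: 1,3‑allylic strain with the cis C15 methyl fixes the rotamer so oxygen is delivered threo to the C13 hydroxyl (sets C14 and C1), while the enal alkene and the alkyne are too electron‑poor to react.

**Step 10**
Reactants: 15
Product: 16 diacetate (1S,3E)-1-{(2R,3R)-3-[(1S)-1-acetoxy-3-(trimethylsilyl)prop-2-yn-1-yl]-3-methyloxiran-2-yl}-3-methyl-5-oxopent-3-en-1-yl acetate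
Conditions: Ac2O, pyridine, DMAP (cat.), CH2Cl2, 0 °C
Reagents that add atoms: acetic anhydride, CC(=O)OC(C)=O
Why: acylation of the secondary alcohol installs the final C13 acetate with retention.

**Step 11**
Reactants: 4; 16
Product: 18 dioxolanone triacetate acid (8R,9S,17R), via lithium aldolate 17 (not isolated)
Conditions: 4, LiN(SiMe3)2 (2.1 equiv), THF, −78 °C; 16, −78 °C; then Ac2O, DMAP, −78 → −20 °C; aq. NaH2PO4
Reagents that add atoms: acetic anhydride, CC(=O)OC(C)=O
Why: Seebach self‑regeneration of stereocentres: the dioxolanone enolate is attacked anti to tert‑butyl (retention at C8); C9 is expected from a chelated chair transition state with the alkenyl residue anti to the branched C17 substituent (the least secure selectivity of the route), and the aldolate is acetylated in situ so it cannot lactonise onto C19.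

**Step 12**
Reactants: 18; 19 prop-2-yn-1-ol
Product: 20 α-hydroxy ynone acid (C7 ketone; C16 alcohol; 2,9,13-triacetate)
Conditions: 19 (3 equiv), n-BuLi (6 equiv), THF, −78 → 0 °C; then 18, −78 °C; aq. NH4Cl
Reagents that add atoms: none
Why: acyl substitution at the acylal‑type dioxolanone carbonyl, the most electrophilic acyl group present: the small acetylide adds once at −78 °C, and the tetrahedral adduct collapses on work‑up with loss of pivalaldehyde to give the C7 ynone and the free C8 hydroxyl.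

**Step 13**
Reactants: 20
Product: 22 γ-lactone (7S; O7–C19), via hydroxy acid 21 (not isolated)
Conditions: RuCl(p-cymene)[(R,R)-TsDPEN] (2 mol%), HCO2H/Et3N (1:1), EtOAc, rt; then PPTS (cat.), CH2Cl2, rt
Reagents that add atoms: none
Why: Noyori asymmetric transfer hydrogenation of the ynone (alkynyl group in the aryl pocket of the catalyst) sets C7 by reagent control, and the γ‑hydroxy acid lactonises onto C19, the only free acyl group within reach.

**Step 14**
Reactants: 22
Product: 24 (5Z)-5-iodoalkene lactone, via alkenylstannane 23 (not isolated)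
Conditions: [Cp*RuCl]4 (2.5 mol%), Bu3SnH (1.05 equiv), CH2Cl2, rt; then I2, 0 °C
Reagents that add atoms: iodine, [I][I]
Why: hydroxyl‑directed ruthenium‑catalysed trans‑hydrostannation puts tin on C5 (proximal to the free C16 hydroxyl) and hydrogen on C6 anti to it; iododestannylation with retention gives iodine cis to C7, while the silyl‑capped alkyne without a free hydroxyl reacts far more slowly.

**Step 15**
Reactants: 24
Product: 25 terminal alkyne iodoalkene (open-chain cembranoid precursor)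
Conditions: AgNO3 (20 mol%), 2,6-lutidine, acetone/H2O, rt
Reagents that add atoms: none
Why: silver‑catalysed protiodesilylation of the alkynylsilane under near‑neutral conditions that spare acetates, epoxide and vinyl iodide.

**Step 16**
Reactants: 25
Product: 26 14-membered cembranoid (5E)-en-3-yne 1,14-epoxide
Conditions: Pd(PPh3)4 (10 mol%), CuI (20 mol%), i-Pr2NH, THF, rt, syringe-pump addition to 1 mM
Reagents that add atoms: none
Why: Sonogashira macrocyclisation forms C4–C5 with retention of alkene geometry; at room temperature zerovalent palladium inserts into the vinyl iodide much faster than it ionises the allylic or propargylic acetates.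

**Step 17**
Reactants: 26
Product: 27 16-O-TBS ether of the cembranoid
Conditions: TBSCl, imidazole, CH2Cl2, 0 °C
Reagents that add atoms: tert-butyldimethylsilyl chloride, CC(C)(C)[Si](C)(C)Cl
Why: selective silylation of the primary allylic alcohol; the tertiary C8 hydroxyl does not react.

**Step 18**
Reactants: 27
Product: 28 3,4-didehydrobriarane core (14β-alcohol; exocyclic C11=C20)
Conditions: Cp2TiCl2 (2.5 equiv), Mn dust (8 equiv), THF, rt (gives Cp2TiCl); 27 added over 4 h (5 mM); dilute HCl work-up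
Reagents that add atoms: none
Why: Proposed new method: single‑electron opening of the trisubstituted epoxide by Cp2TiCl gives the tertiary C1 radical, which adds across the ring to C10 of the E C10=C11 alkene (6‑endo, tertiary C11 radical) and ends by titanium trapping and β‑hydride elimination to the exocyclic C11=C20 alkene; a chair with the C13 acetoxy and C14 titanoxy groups equatorial and C9 equatorial sets C1 and C10 (trans fusion, C15 and H10 axial) and leaves the C14 alcohol equatorial, and the linear C2–C3≡C4–C5 unit makes attack on C6 geometrically impossible; closest known reaction type: titanocene chloride epoxypolyene radical cyclisation and the transannular cyclisation of epoxygermacrolides to eudesmanolides.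

**Step 19**
Reactants: 28
Product: 29 14-ketone
Conditions: Dess–Martin periodinane, NaHCO3, CH2Cl2, 0 °C → rt
Reagents that add atoms: none
Why: Dess–Martin oxidation of the only secondary alcohol under buffered conditions that do not epimerise the adjacent C13 acetate centre.

**Step 20**
Reactants: 29
Product: 30 14α-alcohol
Conditions: LiBH(s-Bu)3 (1.2 equiv), THF, −78 °C; AcOH quench at −78 °C
Reagents that add atoms: none
Why: the bulky hydride attacks equatorially (axial approach is screened by the axial hydrogens at C10 and C12), giving the axial 14α alcohol cis to the C13 acetate; the cold acidic quench prevents acetyl migration.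

**Step 21**
Reactants: 30
Product: 31 12α,14α-diol
Conditions: SeO2 (0.5 equiv), t-BuOOH (3 equiv), CH2Cl2, 0 °C → rt
Reagents that add atoms: tert-butyl hydroperoxide, CC(C)(C)OO
Why: SeO2 allylic hydroxylation (ene reaction then 2,3‑sigmatropic shift) of the isolated 1,1‑disubstituted alkene at its ring CH2 (C12, favoured over the tertiary C10–H), delivering the axial 12α alcohol; the enyne alkene is less nucleophilic.

**Step 22**
Reactants: 31
Product: 32 11,20-epoxide (oxirane oxygen α)
Conditions: VO(acac)2 (5 mol%), t-BuOOH (1.5 equiv), CH2Cl2, 0 °C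
Reagents that add atoms: tert-butyl hydroperoxide, CC(C)(C)OO
Why: vanadium‑catalysed allylic‑alcohol‑directed epoxidation delivers oxygen to the exocyclic alkene on the face of the 12α hydroxyl (sets C11); the only other alkene has no free allylic hydroxyl.

**Step 23**
Reactants: 32
Product: 33 16-O-TBS Juncin Q ((3Z,5E)-diene)
Conditions: H2 (1 atm), Pd/CaCO3 poisoned with Pb(OAc)2, quinoline, EtOAc, rt
Reagents that add atoms: none
Why: Lindlar cis‑semihydrogenation of the ring alkyne gives the Z C3=C4 alkene and stops at the diene.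

**Step 24**
Reactants: 33
Product: 34 Juncin Q
Conditions: HF·pyridine, pyridine, THF, 0 °C
Reagents that add atoms: none
Why: buffered fluoride desilylation frees the C16 alcohol without acyl migration or oxirane opening.

**Compound list**
1 | diethyl (2S)-2-hydroxybutanedioate (diethyl L-malate) | CCOC(=O)C[C@H](O)C(=O)OCC | starting material
2 | diethyl (2S,3R)-2-hydroxy-3-methylbutanedioate | CCOC(=O)[C@H](C)[C@H](O)C(=O)OCC | intermediate
3 | (2S,3R)-2-hydroxy-3-methylbutanedioic acid | OC(=O)[C@H](C)[C@H](O)C(=O)O | intermediate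
4 | (2R)-2-[(2S,4S)-2-tert-butyl-5-oxo-1,3-dioxolan-4-yl]propanoic acid (cis acetal) | CC(C)(C)[C@H]1O[C@@H]([C@@H](C)C(=O)O)C(=O)O1 | intermediate
5 | 2,2-dimethoxyacetaldehyde | COC(OC)C=O | starting material
6 | 2-(triphenyl-λ5-phosphanylidene)propanal | CC(C=O)=P(c1ccccc1)(c1ccccc1)c1ccccc1 | starting material
7 | (2E)-4,4-dimethoxy-2-methylbut-2-enal | O=C/C(C)=C/C(OC)OC | intermediate
8 | ethynyl(trimethyl)silane | C#C[Si](C)(C)C | starting material
9 | (3R,4E)-6,6-dimethoxy-4-methyl-1-(trimethylsilyl)hex-4-en-1-yn-3-ol, present as its methylzinc alkoxide | C[Si](C)(C)C#C[C@H](O)/C(C)=C/C(OC)OC | intermediate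
10 | (3R,4E)-6,6-dimethoxy-4-methyl-1-(trimethylsilyl)hex-4-en-1-yn-3-yl acetate | C[Si](C)(C)C#C[C@H](OC(C)=O)/C(C)=C/C(OC)OC | intermediate
11 | (3R,4E)-4-methyl-6-oxo-1-(trimethylsilyl)hex-4-en-1-yn-3-yl acetate | C[Si](C)(C)C#C[C@H](OC(C)=O)/C(C)=C/C=O | intermediate
12 | 3-methylbut-2-enal | CC(C)=CC=O | starting material
13 | tert-butyl(dimethyl){[(1E)-3-methylbuta-1,3-dien-1-yl]oxy}silane | CC(=C)/C=C/O[Si](C)(C)C(C)(C)C | intermediate
14 | (3R,4E,6S,8E)-6-hydroxy-4,8-dimethyl-10-oxo-1-(trimethylsilyl)deca-4,8-dien-1-yn-3-yl acetate | O=C/C=C(\C)C[C@H](O)/C=C(\C)[C@@H](OC(C)=O)C#C[Si](C)(C)C | intermediate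
15 | (1S)-1-{(2R,3R)-3-[(1S,3E)-1-hydroxy-3-methyl-5-oxopent-3-en-1-yl]-2-methyloxiran-2-yl}-3-(trimethylsilyl)prop-2-yn-1-yl acetate (1,14-epoxide threo to the C13 hydroxyl) | O=C/C=C(\C)C[C@H](O)[C@H]1O[C@]1(C)[C@@H](OC(C)=O)C#C[Si](C)(C)C | intermediate
16 | (1S,3E)-1-{(2R,3R)-3-[(1S)-1-acetoxy-3-(trimethylsilyl)prop-2-yn-1-yl]-3-methyloxiran-2-yl}-3-methyl-5-oxopent-3-en-1-yl acetate | O=C/C=C(\C)C[C@H](OC(C)=O)[C@H]1O[C@]1(C)[C@@H](OC(C)=O)C#C[Si](C)(C)C | intermediate
17 | aldol adduct of 4 and 16, drawn as the hydroxy acid (formed as the dilithium salt): dioxolanone ring carbon C8 bonded to C9 carbinol, C8 and C9 as in 34 | CC(C)(C)[C@H]1O[C@]([C@@H](C)C(=O)O)([C@@H](O)/C=C(\C)C[C@H](OC(C)=O)[C@H]2O[C@]2(C)[C@@H](OC(C)=O)C#C[Si](C)(C)C)C(=O)O1 | intermediate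
18 | 9-O-acetate of 17 (2,9,13-triacetate; dioxolanone carbonyl is C7; free C19 acid) | CC(C)(C)[C@H]1O[C@]([C@@H](C)C(=O)O)([C@@H](OC(C)=O)/C=C(\C)C[C@H](OC(C)=O)[C@H]2O[C@]2(C)[C@@H](OC(C)=O)C#C[Si](C)(C)C)C(=O)O1 | intermediate
19 | prop-2-yn-1-ol | C#CCO | starting material
20 | α-hydroxy ynone acid: C7 ketone joined to C6≡C5–C16H2OH, tertiary C8 alcohol, C19 acid, 2,9,13-triacetate, 1,14-epoxide, silyl alkyne | OCC#CC(=O)[C@@](O)([C@@H](C)C(=O)O)[C@@H](OC(C)=O)/C=C(\C)C[C@H](OC(C)=O)[C@H]1O[C@]1(C)[C@@H](OC(C)=O)C#C[Si](C)(C)C | intermediate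
21 | (7S)-propargylic alcohol of 20 (γ-hydroxy acid) | OCC#C[C@H](O)[C@@](O)([C@@H](C)C(=O)O)[C@@H](OC(C)=O)/C=C(\C)C[C@H](OC(C)=O)[C@H]1O[C@]1(C)[C@@H](OC(C)=O)C#C[Si](C)(C)C | intermediate
22 | γ-lactone (O7–C19) with C7, C8, C17 as in 34; C5≡C6 alkyne; free C16 alcohol | OCC#C[C@@H]1OC(=O)[C@H](C)[C@@]1(O)[C@@H](OC(C)=O)/C=C(\C)C[C@H](OC(C)=O)[C@H]2O[C@]2(C)[C@@H](OC(C)=O)C#C[Si](C)(C)C | intermediate
23 | (5Z)-5-tributylstannyl alkene from 22 (tin cis to C7) | OC/C([Sn](CCCC)(CCCC)CCCC)=C/[C@@H]1OC(=O)[C@H](C)[C@@]1(O)[C@@H](OC(C)=O)/C=C(\C)C[C@H](OC(C)=O)[C@H]2O[C@]2(C)[C@@H](OC(C)=O)C#C[Si](C)(C)C | intermediate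
24 | (5Z)-5-iodo alkene (iodine cis to C7), silyl alkyne retained | OC/C(I)=C/[C@@H]1OC(=O)[C@H](C)[C@@]1(O)[C@@H](OC(C)=O)/C=C(\C)C[C@H](OC(C)=O)[C@H]2O[C@]2(C)[C@@H](OC(C)=O)C#C[Si](C)(C)C | intermediate
25 | terminal alkyne of 24 | OC/C(I)=C/[C@@H]1OC(=O)[C@H](C)[C@@]1(O)[C@@H](OC(C)=O)/C=C(\C)C[C@H](OC(C)=O)[C@H]2O[C@]2(C)[C@@H](OC(C)=O)C#C | intermediate
26 | 14-membered cembranoid: C3≡C4, (5E)-alkene, (10E)-alkene, 1,14-epoxide, 2,9,13-triacetate, 7,19-lactone, free C16 and C8 alcohols | OC/C1=C/[C@@H]2OC(=O)[C@H](C)[C@@]2(O)[C@@H](OC(C)=O)/C=C(\C)C[C@H](OC(C)=O)[C@H]3O[C@]3(C)[C@@H](OC(C)=O)C#C1 | intermediate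
27 | 16-O-tert-butyldimethylsilyl ether of 26 | CC(C)(C)[Si](C)(C)OC/C1=C/[C@@H]2OC(=O)[C@H](C)[C@@]2(O)[C@@H](OC(C)=O)/C=C(\C)C[C@H](OC(C)=O)[C@H]3O[C@]3(C)[C@@H](OC(C)=O)C#C1 | intermediate
28 | bicyclic core: C1–C10 bond, C1 and C10 as in 34, 14β-alcohol (epimer of 34 at C14), exocyclic C11=C20, C3≡C4 in the ten-membered ring | CC(=O)O[C@H]1CC(=C)[C@@H]2[C@H](OC(C)=O)[C@@]3(O)[C@H](/C=C(CO[Si](C)(C)C(C)(C)C)\C#C[C@H](OC(C)=O)[C@@]2(C)[C@@H]1O)OC(=O)[C@@H]3C | intermediate
29 | 14-ketone of 28 | CC(=O)O[C@H]1CC(=C)[C@@H]2[C@H](OC(C)=O)[C@@]3(O)[C@H](/C=C(CO[Si](C)(C)C(C)(C)C)\C#C[C@H](OC(C)=O)[C@@]2(C)C1=O)OC(=O)[C@@H]3C | intermediate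
30 | 14α-alcohol (C14 as in 34) | CC(=O)O[C@H]1CC(=C)[C@@H]2[C@H](OC(C)=O)[C@@]3(O)[C@H](/C=C(CO[Si](C)(C)C(C)(C)C)\C#C[C@H](OC(C)=O)[C@@]2(C)[C@H]1O)OC(=O)[C@@H]3C | intermediate
31 | 12α,14α-diol with exocyclic C11=C20 | CC(=O)O[C@H]1[C@@H](O)C(=C)[C@@H]2[C@H](OC(C)=O)[C@@]3(O)[C@H](/C=C(CO[Si](C)(C)C(C)(C)C)\C#C[C@H](OC(C)=O)[C@@]2(C)[C@H]1O)OC(=O)[C@@H]3C | intermediate
32 | 11,20-epoxide (all ring stereocentres as in 34; C3≡C4 alkyne; 16-O-silyl) | CC(=O)O[C@H]1[C@@H](O)[C@]2(CO2)[C@@H]2[C@H](OC(C)=O)[C@@]3(O)[C@H](/C=C(CO[Si](C)(C)C(C)(C)C)\C#C[C@H](OC(C)=O)[C@@]2(C)[C@H]1O)OC(=O)[C@@H]3C | intermediate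
33 | 16-O-tert-butyldimethylsilyl Juncin Q | CC(=O)O[C@H]1[C@@H](O)[C@]2(CO2)[C@@H]2[C@H](OC(C)=O)[C@@]3(O)[C@H](/C=C(CO[Si](C)(C)C(C)(C)C)\C=C/[C@H](OC(C)=O)[C@@]2(C)[C@H]1O)OC(=O)[C@@H]3C | intermediate
34 | Juncin Q: (1R,2S,3Z,5E,7S,8S,9S,10S,11R,12R,13R,14R,17R)-2,9,13-triacetoxy-11,20-epoxy-8,12,14,16-tetrahydroxybriara-3,5-dien-19,7-olide | CC(=O)O[C@H]1[C@@H](O)[C@]2(CO2)[C@@H]2[C@H](OC(C)=O)[C@@]3(O)[C@H](/C=C(CO)\C=C/[C@H](OC(C)=O)[C@@]2(C)[C@H]1O)OC(=O)[C@@H]3C | target

**Step count and risks**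
Total steps: 24. Longest linear sequence: 20 steps (steps 4, 5, 6, 8, 9, 10, then 11 to 24).

Most likely to fail, step 18 (transannular radical closure to a strained ten‑membered enyne). If the C1 radical is reduced or eliminated faster than it closes across the ring, the order of ring formation is reversed. The fallback sets out from 25: silylation of the primary alcohol (TBSCl, imidazole) gives the open-chain silyl ether F1. Treating F1 with Cp2TiCl as in step 18 is then an ordinary open‑chain epoxide–alkene radical cyclisation through the same all‑equatorial chair and gives the cyclohexane F2, which carries the iodoalkene and alkyne arms on adjacent equatorial positions. Sonogashira coupling (Pd(PPh3)4, CuI, i-Pr2NH, high dilution) then closes the ten‑membered ring and comes back to the route at 28.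

Second, step 11 (configuration at C9 in the aldol). If the aldol gives mainly the C9 epimer, C9 is set by reduction instead of by C–C bond formation. The fallback sets out from 16: Pinnick oxidation (NaClO2, NaH2PO4, 2-methylbut-2-ene) gives the enoic acid F3, and carbonyldiimidazole converts it into the acyl imidazole F4. C‑Acylation of the dianion of 4 (LiN(SiMe3)2, −78 °C) with F4 gives the C9 enone F5. Reduction of F5 with (R)-2-methyl-CBS-oxazaborolidine and catecholborane at −78 °C, with acetylation in the same flask (Ac2O, DMAP) before acidification so that the alcohol cannot lactonise onto C19, comes back to the route at 18.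

Third, step 21 (site and face selectivity of the SeO2 hydroxylation). If other allylic positions compete or the 12β alcohol forms, the oxygen is introduced at the ketone level. The fallback sets out from 30: allylic oxidation with Rh2(cap)4 (1 mol%) and t-BuOOH gives the α-methylene ketone F6 (C12 ketone). Reduction with NaBH4 and CeCl3·7H2O in MeOH at −78 °C, where the axial 14α hydroxyl blocks axial hydride delivery so the hydride enters equatorially, gives the axial 12α alcohol and comes back to the route at 31.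

**Further compounds**
F1 | step 18 | 16-O-tert-butyldimethylsilyl ether of 25 (open chain) | CC(C)(C)[Si](C)(C)OC/C(I)=C/[C@@H]1OC(=O)[C@H](C)[C@@]1(O)[C@@H](OC(C)=O)/C=C(\C)C[C@H](OC(C)=O)[C@H]2O[C@]2(C)[C@@H](OC(C)=O)C#C
F2 | step 18 | cyclohexane from F1: C1–C10 bond, 14β-alcohol, exocyclic C11=C20, iodoalkene lactone arm on C10 (via C9), acetoxy propynyl arm on C1 | CC(=O)O[C@H]1CC(=C)[C@H]([C@H](OC(C)=O)[C@@]2(O)[C@H](/C=C(I)/CO[Si](C)(C)C(C)(C)C)OC(=O)[C@@H]2C)[C@](C)([C@@H]1O)[C@@H](OC(C)=O)C#C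
F3 | step 11 | carboxylic acid from 16 (C9 acid) | OC(=O)/C=C(\C)C[C@H](OC(C)=O)[C@H]1O[C@]1(C)[C@@H](OC(C)=O)C#C[Si](C)(C)C
F4 | step 11 | acyl imidazole of F3 | O=C(/C=C(\C)C[C@H](OC(C)=O)[C@H]1O[C@]1(C)[C@@H](OC(C)=O)C#C[Si](C)(C)C)n1ccnc1
F5 | step 11 | C9 enone: dioxolanone 4 acylated at C8 | CC(C)(C)[C@H]1O[C@]([C@@H](C)C(=O)O)(C(=O)/C=C(\C)C[C@H](OC(C)=O)[C@H]2O[C@]2(C)[C@@H](OC(C)=O)C#C[Si](C)(C)C)C(=O)O1
F6 | step 21 | 11(20)-en-12-one from 30 | CC(=O)O[C@H]1C(=O)C(=C)[C@@H]2[C@H](OC(C)=O)[C@@]3(O)[C@H](/C=C(CO[Si](C)(C)C(C)(C)C)\C#C[C@H](OC(C)=O)[C@@]2(C)[C@H]1O)OC(=O)[C@@H]3C
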